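6.10 d is what I read from the alpha run for one decay turnover: the time in which target falls by a factor e while the solid substrate reads about zero, here 0.4 % and then 0 %, between 2.08 d and 6.00 d.

| flask | solid substrate | partner | remark | time |
|---|---|---|---|---|
| alpha | 0.43 M | 1.9 M | run made earlier |  |
| eta | 1.7 M | 1.9 M | run made earlier |  |
| north-east | 0.50 M | 1.90 M |  | 8.0 d |
| west | 1.0 M | 1.90 M |  | 8.0 d |
| south-west | 2.0 M | 1.90 M |  | 8.0 d |

| run | time / d | target / % | solid substrate / % |
|---|---|---|---|
| alpha | 0.417 | 15.0 | 56.1 |
| alpha | 0.833 | 35.5 | 17.2 |
| alpha | 1.25 | 48.6 | 0 |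
| alpha | 2.08 | 46.0 | 0.4 |
| alpha | 3.00 | 37.9 | 0.7 |
| alpha | 6.00 | 24.2 | 0 |
| eta | 0.417 | 3.8 | 89.2 |
| eta | 1.04 | 10.8 | 74.8 |
| eta | 2.08 | 16.0 | 51.5 |
| eta | 3.00 | 16.6 | 33.2 |
| eta | 4.00 | 16.1 | 12.5 |
| eta | 6.00 | 11.5 | 0 |

(standard deviation of a reading: 0.5 percentage points)

1. [target] at the end for north-east, west, south-west, in this order
2. how that number moves from the first to the last of them (rises all the way / hardly changes / falls, then rises / falls all the way / rises, then falls)

The eta run loses solid substrate at 0.364 M/d, and I take that rate as steady. Dividing each charge by it, the solid lasts 1.37 d in north-east, 2.75 d in west and 5.50 d in south-west. The time left after that, counted in turnovers, is 1.09, 0.861 and 0.410. South-west therefore sits through fewer turnovers than north-east. The best target reading is also higher in eta, at 0.282 M, than in alpha, at 0.209 M. So I expect the row to rise.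

The forecast gives 0.09 M, 0.115 M and 0.13 M, so rises all the way, and it grants south-west “about 2.7 d of decay”.

The flask gives 0.0868 M, 0.0997 M and 0.129 M, so rises all the way.

    solid substrate ⇌ dissolved substrate, rate k1*(cs1 - [dissolved substrate]) while solid is left; crystals form when [dissolved substrate] > cs1 (solubility = 0.630 M, k = 0.0340 /h)
    dissolved substrate + target → side product (k = 0.120 /M/h)
    dissolved substrate + partner ⇌ target (K = 2.20 /M, k = 0.0520 /M/h)

In north-east at the asked time, the relaxation half-life of the reversible step between dissolved substrate, partner and target (a pre-equilibrium), that step taken alone and both ways together, is 0.265 d, shorter than the run's 8.0 d and shorter than the 2.8 d half-life of dissolved substrate through side product. The span from 4.00 d to 8.00 d is 0.655 turnovers, which by my count takes target in north-east from 29.7 % of the charge to 15.4 % against the flask's 17.4 %, and target in west from 21.3 % to 11.1 % against the flask's 9.97 %.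

The data were computed with constants of no real substance, noise included.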